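**Plan**

1. Numbering: ring A = C1, C2, C3(=O), C4(CH3, C19H2OAc), C5, C10. Ring B = C5, C6(=O), C7(OH), C8(CH3), C9(CH3, chain C11–C15 with CH3 on C13), C10. The C5=C10 alkene belongs to both rings.
2. Enabling feature: quaternary C4 holds an oxidised one-carbon arm (C19) and sits on C5, the far end of the allyl unit C1–C10=C5. With C19 as a carbonyl bound through oxygen to C1, the atoms C4=C19–O–C1–C10=C5 form an allyl ketene-acetal array inside a δ-lactone.
3. Cuts, last to first: C13=C14 (olefination); the C7–O bond and the C3/C6/C19 oxidation levels; C4–C5 (Ireland–Claisen ring contraction); O–C19 (lactone); C1–C10 (Nozaki–Hiyama–Kishi); C3–C4 (aldol); C8–CH3 (methylenation); C9–C11 (Michael addition).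
4. Forward order: ring B is bought as 2-methylcyclohexane-1,3-dione and dressed. A C1–C4/C19 aldehyde is joined at C10, the temporary lactone closes, and C6 is raised to the enone. Ring A then forms while the lactone opens, and the chain, acetate, C7 oxygen and C3 ketone follow.
5. Stereochemistry: C9 comes from an oxazaborolidine-catalysed desymmetrising reduction, C1 from a second catalyst-controlled ketone reduction, C4 from C1 by suprafacial 1,3-chirality transfer, and the E-alkene from a Horner–Wadsworth–Emmons reaction.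
6. C1, C3, C5, C6, C7 and C8 are relay centres only. Each is set to help the key step or left open, and none remains a stereocentre in the target.

Key step: step 16

**Remarks**
- TMS = trimethylsilyl, TBS = tert-butyldimethylsilyl, TBDPS = tert-butyldiphenylsilyl, Xc = (R)-4-benzyl-2-oxooxazolidin-3-yl, ketal chain = CH2CH2C(CH3)(OCH2CH2O).
- Compounds 1, 2, 10 and 11 are taken to be purchasable.
- C1 in 16 and C6 in 27 and 28 are carried as epimer mixtures because both centres are removed again. Their SMILES carry no descriptor at these atoms.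
- The C7 enol of the C6,C7-dione is taken to be the stable tautomer, as drawn for the target.

Step 1
Reactants: 1 2-methylcyclohexane-1,3-dione; 2 methyl vinyl ketone
Product: 3 2-methyl-2-(3-oxobutyl)cyclohexane-1,3-dione
Conditions: H2O, AcOH (cat.), hydroquinone (cat.), 75 °C
Reagents that add atoms: none
Why: Michael addition of the acidic cyclic 1,3-dione to the enone stops at the triketone in weakly acidic water and makes the C9–C11 bond, C9 still being prochiral.

Step 2
Reactants: 3 2-methyl-2-(3-oxobutyl)cyclohexane-1,3-dione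
Product: 4 2-methyl-2-[2-(2-methyl-1,3-dioxolan-2-yl)ethyl]cyclohexane-1,3-dione
Conditions: (Me3SiOCH2)2, Me3SiOTf (cat.), CH2Cl2, −78 °C
Reagents that add atoms: 1,2-bis(trimethylsilyloxy)ethane, C[Si](C)(C)OCCO[Si](C)(C)C
Why: Aprotic silyl-transfer ketalisation picks the unhindered methyl ketone over the two ring ketones flanked by quaternary C9 and is too cold for aldol cyclisation.

Step 3
Reactants: 4 2-methyl-2-[2-(2-methyl-1,3-dioxolan-2-yl)ethyl]cyclohexane-1,3-dione
Product: 5 (2S,3S)-3-hydroxy-2-methyl-2-[2-(2-methyl-1,3-dioxolan-2-yl)ethyl]cyclohexan-1-one (carbinol = C10, ketone = C8, OH cis to the chain)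
Conditions: (R)-2-methyl-CBS-oxazaborolidine (20 mol %), catecholborane (1 equiv), toluene, −78 to −40 °C; MeOH, pH 7 buffer
Reagents that add atoms: none
Why: This is a Corey–Bakshi–Shibata reduction used as a desymmetrisation, in which the (R)-catalyst makes an S carbinol with quaternary C9 as the large flank, hydride prefers the ring face carrying the C9 methyl, and only one of the two enantiotopic carbonyls meets both demands, which fixes C9.

Step 4
Reactants: 5 hydroxy ketone
Product: 6 (1S,2R)-2-methyl-3-methylidene-2-[2-(2-methyl-1,3-dioxolan-2-yl)ethyl]cyclohexan-1-ol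
Conditions: Zn, CH2Br2, TiCl4 (pre-aged in THF), CH2Cl2, 0 °C to rt
Reagents that add atoms: dibromomethane, BrCBr
Why: Lombardo methylenation is non-basic and copes with hindered ketones, so the β-hydroxy ketone cannot open by retro-aldol cleavage, which would racemise C9.

Step 5
Reactants: 6 methylidene alcohol
Product: 7 (1S,2R,3R)-2,3-dimethyl-2-[2-(2-methyl-1,3-dioxolan-2-yl)ethyl]cyclohexan-1-ol (C8 methyl cis to the chain)
Conditions: H2 (1 atm), PtO2 (cat.), EtOAc, rt
Reagents that add atoms: none
Why: Heterogeneous hydrogenation of the 1,1-disubstituted alkene should occur on the ring face opposite to the axial C9 chain, which puts the C8 methyl cis to the chain and away from the face used in step 16, and C8 is erased in step 26 in any case.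

Step 6
Reactants: 7 dimethylcyclohexanol
Product: 8 (2R,3R)-2,3-dimethyl-2-[2-(2-methyl-1,3-dioxolan-2-yl)ethyl]cyclohexan-1-one
Conditions: Dess–Martin periodinane, NaHCO3, CH2Cl2, 0 °C to rt
Reagents that add atoms: none
Why: Buffered Dess–Martin oxidation of the secondary alcohol leaves the ketal and the non-epimerisable centres C8 and C9 untouched.

Step 7
Reactants: 8 ring B ketone
Product: 9 (5R,6R)-5,6-dimethyl-6-[2-(2-methyl-1,3-dioxolan-2-yl)ethyl]cyclohex-1-en-1-yl trifluoromethanesulfonate
Conditions: LiN(iPr)2, THF, −78 °C; PhNTf2, −78 to 0 °C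
Reagents that add atoms: N-phenylbis(trifluoromethanesulfonimide), O=S(=O)(N(c1ccccc1)S(=O)(=O)C(F)(F)F)C(F)(F)F
Why: Enolate O-triflation is regiochemically unambiguous because C9 is quaternary, so the enolate can form only towards C5 and defines the C10=C5 alkene.

Step 8
Reactants: 10 (R)-4-benzyl-3-propionyloxazolidin-2-one; 11 3-(benzyloxy)propanal
Product: 12 (R)-4-benzyl-3-[(2R,3S)-5-(benzyloxy)-3-hydroxy-2-methylpentanoyl]oxazolidin-2-one
Conditions: Bu2BOTf, Et3N, CH2Cl2, 0 °C; 11, −78 to 0 °C; H2O2, MeOH, pH 7 buffer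
Reagents that add atoms: none
Why: The Evans syn aldol reaction runs through the Z boron enolate and a chair transition state, and the (R)-auxiliary is needed because it gives 3S, the configuration that later places the C3 oxygen trans to ring B on the lactone, while 4R is lost on enolisation.

Step 9
Reactants: 12 aldol adduct
Product: 13 (R)-4-benzyl-3-[(2R,3S)-5-(benzyloxy)-3-(tert-butyldimethylsilyloxy)-2-methylpentanoyl]oxazolidin-2-one
Conditions: tBuMe2SiOTf, 2,6-lutidine, CH2Cl2, 0 °C
Reagents that add atoms: tert-butyldimethylsilyl trifluoromethanesulfonate, CC(C)(C)[Si](C)(C)OS(=O)(=O)C(F)(F)F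
Why: Silylation with the silyl triflate and a hindered pyridine base protects the aldol hydroxyl without retro-aldol cleavage.

Step 10
Reactants: 13 silyl ether
Product: 14 (R)-4-benzyl-3-[(2R,3S)-3-(tert-butyldimethylsilyloxy)-5-hydroxy-2-methylpentanoyl]oxazolidin-2-one
Conditions: H2 (1 atm), Pd(OH)2/C, EtOAc, rt
Reagents that add atoms: none
Why: Hydrogenolysis cleaves only the benzyl ether, and the neutral medium keeps the δ-hydroxy imide from lactonising too early.

Step 11
Reactants: 14 primary alcohol
Product: 15 (3S,4R)-3-(tert-butyldimethylsilyloxy)-4-methyl-5-oxo-5-Xc-pentanal (C1 aldehyde of the C1–C4/C19 fragment)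
Conditions: Dess–Martin periodinane, NaHCO3, CH2Cl2, 0 °C
Reagents that add atoms: none
Why: Buffered Dess–Martin oxidation gives the β-silyloxy aldehyde without elimination or epimerisation.

Step 12
Reactants: 9 ring B enol triflate; 15 aldehyde
Product: 16 C1 allylic alcohol (both C1 epimers): ring B cyclohexene bearing at C10 the chain C1H(OH)–C2H2–C3H(OTBS)–C4H(CH3)–C19(=O)–Xc
Conditions: CrCl2 (excess), NiCl2 (1 mol %), DMF, rt to 50 °C
Reagents that add atoms: none
Why: In the Nozaki–Hiyama–Kishi coupling the alkenylchromium reagent formed under nickel catalysis adds to the aldehyde only, sparing imide, ketal and silyl ether, and the C1 epimers need no separation because step 13 removes the centre.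

Step 13
Reactants: 16 allylic alcohol
Product: 17 C1 enone (C1=O conjugated with C10=C5, otherwise as 16)
Conditions: Dess–Martin periodinane, NaHCO3, CH2Cl2, 0 °C to rt
Reagents that add atoms: none
Why: Dess–Martin oxidation of the allylic alcohol merges both epimers into one enone.

Step 14
Reactants: 17 C1 enone
Product: 19 (3R,4S,6R)-4-(tert-butyldimethylsilyloxy)-3-methyl-6-{(5R,6R)-5,6-dimethyl-6-[2-(2-methyl-1,3-dioxolan-2-yl)ethyl]cyclohex-1-en-1-yl}oxan-2-one, via 1R hydroxy imide 18 (not isolated)
Conditions: (S)-2-methyl-CBS-oxazaborolidine (0.5 equiv), catecholborane, toluene, −78 °C; MeOH; then DMAP (cat.), Et3N, CH2Cl2, rt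
Reagents that add atoms: none
Why: The Corey–Bakshi–Shibata reduction, with the ring B alkenyl group as large flank and C2H2 as small flank, gives the 1R alcohol under catalyst control independent of C9, and the δ-hydroxy imide then closes the six-membered lactone by acyl transfer with loss of the auxiliary.

Step 15
Reactants: 19 cyclohexenyl lactone
Product: 20 (3R,4S,6R)-4-(tert-butyldimethylsilyloxy)-3-methyl-6-{(5R,6R)-5,6-dimethyl-3-oxo-6-[2-(2-methyl-1,3-dioxolan-2-yl)ethyl]cyclohex-1-en-1-yl}oxan-2-one (C6 enone lactone)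
Conditions: Rh2(C6H10NO)4 (dirhodium tetracaprolactamate, 1 mol %), tBuOOH, NaHCO3, CH2Cl2, rt
Reagents that add atoms: tert-butyl hydroperoxide, CC(C)(C)OO
Why: In this dirhodium-catalysed allylic oxidation to the enone C6H2 is the only allylic methylene, since C9 is quaternary and C1–H is tertiary and deactivated by the acyloxy group.

Step 16
Reactants: 20 C6 enone lactone
Product: 23 (3S,4R,5R,8R,9R) bicyclic C19 carboxylic acid (C4 quaternary; C1=C10 alkene; C6 ketone; C3 OTBS; ketal chain), via bis-silylated ketene acetal 21 (not isolated), via rearranged trimethylsilyl ester 22 (not isolated)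
Conditions: LiN(iPr)2 (3.5 equiv) and Me3SiCl (8 equiv) premixed, THF, −95 °C; add 20; Et3N; to rt; toluene, 90 °C; 10% aq. citric acid, THF, 0 °C
Reagents that add atoms: chlorotrimethylsilane, C[Si](C)(C)Cl (its silyl groups are held by 21 and 22 and are lost again in 23)
Why: With the chlorosilane present from the start, excess amide base turns the enone by α′-deprotonation at C7 into its 2-silyloxydiene and the lactone into the ring-locked silyl ketene acetal 21 before the C3 silyloxy group can be expelled, and on heating 21 undergoes a concerted suprafacial [3,3] shift (C4–C5 forms, C1–O breaks, the alkene moves to C1=C10) to 22, which mild acid hydrolyses to 23. The closest known reaction type is the Ireland–Claisen ring contraction of 6-alkenyl δ-lactone silyl ketene acetals to cyclohexenecarboxylic acids. Ring A (C1, C2, C3, C4, C5, C10) closes as a six-membered carbocycle by pericyclic C4–C5 bonding across the boat-shaped lactone in a bicyclo[2.2.2]octane-like transition state, while the two-atom O–C19 bridge is released as the carboxyl group. C4 is controlled by C1 alone, because the ketene acetal, whose geometry the ring fixes, reaches C5 only on the face of the allyl unit from which oxygen departs, so 1R places C19 on that face and the methyl on the other (4R in 23, 4S in the target after the change of priorities), and the same event sets C5 (5R, erased in step 18). The step needs α′- rather than γ-enolisation of the enone (kinetic base, and C1–H lies in the enone plane to avoid allylic strain against C9) and survival of the β-silyloxy group (internal quench at low temperature). It also needs an open ring B face, which is secured because C6 is planar and the C9 chain, the C8 methyl and the trans C3 silyloxy group all point away from the forming bond, only the C9 methyl lying on that side.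

Step 17
Reactants: 23 keto acid
Product: 24 methyl ester of 23
Conditions: Me3SiCHN2, toluene/MeOH, 0 °C
Reagents that add atoms: (trimethylsilyl)diazomethane, C[Si](C)(C)C=[N+]=[N-]
Why: Diazoalkane esterification of the hindered acid is neutral, leaves the β,γ-unsaturated ketone and the ketal alone, and removes the carboxyl group as a possible nucleophile towards C10.

Step 18
Reactants: 24 methyl ester
Product: 25 C5=C10 enone methyl ester with free side-chain methyl ketone (C3 OTBS kept)
Conditions: 2 M HCl, THF, rt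
Reagents that add atoms: water, O
Why: Aqueous acid hydrolyses the dioxolane and, through the dienol, carries out the classical isomerisation of a β,γ- to an α,β-unsaturated ketone, giving the tetrasubstituted C5=C10 enone and erasing C5.

Step 19
Reactants: 25 enone methyl ketone
Product: 26 ethyl (E)-enoate (chain C11H2–C12H2–C13(CH3)=C14H–C15O2Et; otherwise as 25)
Conditions: (EtO)2P(O)CH2CO2Et, NaH, THF, 0 °C to rt
Reagents that add atoms: triethyl phosphonoacetate, CCOC(=O)CP(=O)(OCC)OCC
Why: The Horner–Wadsworth–Emmons olefination attacks the unhindered methyl ketone rather than the hindered tetrasubstituted enone and favours the E-trisubstituted enoate, the minor Z isomer being removed by chromatography.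

Step 20
Reactants: 26 enoate
Product: 27 triol (C19H2OH, C6H(OH) as epimers, C15H2OH; C3 OTBS)
Conditions: iBu2AlH (excess), CH2Cl2, −78 to 0 °C; Rochelle salt
Reagents that add atoms: none
Why: Hydride reduction takes both esters to primary alcohols before any acetate is present and reduces the enone by 1,2-addition to an allylic alcohol whose configuration is irrelevant because step 22 reoxidises it.

Step 21
Reactants: 27 triol
Product: 28 C15 TBDPS ether of 27
Conditions: tBuPh2SiCl (1.05 equiv), imidazole, CH2Cl2, −20 to 0 °C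
Reagents that add atoms: tert-butylchlorodiphenylsilane, CC(C)(C)[Si](Cl)(c1ccccc1)c2ccccc2
Why: Sterically governed silylation lets the bulky chlorosilane take the unhindered primary allylic C15 hydroxyl in preference to the neopentyl C19 and the secondary C6 hydroxyl.

Step 22
Reactants: 28 diol
Product: 29 C6 enone with free C19H2OH
Conditions: MnO2 (activated, excess), CH2Cl2, rt
Reagents that add atoms: none
Why: MnO2 oxidises only the allylic alcohol, so the C6 enone returns while the saturated primary C19 alcohol stays.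

Step 23
Reactants: 29 enone alcohol
Product: 30 C19 acetate of 29
Conditions: Ac2O, Et3N, DMAP (cat.), CH2Cl2, rt
Reagents that add atoms: acetic anhydride, CC(=O)OC(C)=O
Why: DMAP-catalysed acylation meets a single free hydroxyl group.

Step 24
Reactants: 30 enone acetate
Product: 31 C7 α′-hydroxy enone (OH trans to the C8 methyl)
Conditions: NaN(SiMe3)2 (1.1 equiv), THF, −78 °C; 3-phenyl-2-(phenylsulfonyl)oxaziridine, −78 °C; aq. NH4Cl
Reagents that add atoms: 3-phenyl-2-(phenylsulfonyl)oxaziridine, O=S(=O)(N1OC1c2ccccc2)c3ccccc3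
Why: Kinetic α′-deprotonation at C7, which a silazide base achieves on a ketone much faster than on an acetate at −78 °C, is followed by Davis enolate hydroxylation, expected on the face opposite to the C8 methyl and the C9 chain, and C7 becomes sp2 in step 26.

Step 25
Reactants: 31 hydroxy enone
Product: 32 C3,C7-diol (TBDPS and acetate kept)
Conditions: 48% aq. HF, MeCN, 0 °C to rt
Reagents that add atoms: none
Why: Acidic fluoride desilylation distinguishes the TBS ether from the far more acid-stable TBDPS ether.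

Step 26
Reactants: 32 diol
Product: 34 C15 TBDPS ether of the target, via trione 33 (not isolated)
Conditions: Dess–Martin periodinane (3 equiv), NaHCO3, CH2Cl2, 0 °C to rt; silica gel
Reagents that add atoms: none
Why: Dess–Martin oxidation of both secondary alcohols gives the C3 ketone and the C6,C7-dione, which can enolise only towards C8 and settles as the hydrogen-bonded diosphenol, erasing C7 and C8.

Step 27
Reactants: 34 silyl ether
Product: 35 CNP0512382.1, (4S,9S)
Conditions: HF·pyridine, pyridine, THF, 0 °C to rt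
Reagents that add atoms: none
Why: Buffered fluoride desilylation frees the allylic alcohol without base or strong acid, so the acetate, the retro-aldol-prone C4 arm and the rearrangement-prone 4,4-disubstituted dienone survive.

**Compound list**

1 | 2-methylcyclohexane-1,3-dione | CC1C(=O)CCCC1=O | starting material
2 | methyl vinyl ketone | CC(=O)C=C | starting material
3 | 2-methyl-2-(3-oxobutyl)cyclohexane-1,3-dione | CC(=O)CCC1(C)C(=O)CCCC1=O | intermediate
4 | 2-methyl-2-[2-(2-methyl-1,3-dioxolan-2-yl)ethyl]cyclohexane-1,3-dione | CC1(CCC2(C)C(=O)CCCC2=O)OCCO1 | intermediate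
5 | (2S,3S)-3-hydroxy-2-methyl-2-[2-(2-methyl-1,3-dioxolan-2-yl)ethyl]cyclohexan-1-one | O=C1CCC[C@H](O)[C@]1(C)CCC2(C)OCCO2 | intermediate
6 | (1S,2R)-2-methyl-3-methylidene-2-[2-(2-methyl-1,3-dioxolan-2-yl)ethyl]cyclohexan-1-ol | C=C1CCC[C@H](O)[C@]1(C)CCC2(C)OCCO2 | intermediate
7 | (1S,2R,3R)-2,3-dimethyl-2-[2-(2-methyl-1,3-dioxolan-2-yl)ethyl]cyclohexan-1-ol | C[C@@H]1CCC[C@H](O)[C@]1(C)CCC2(C)OCCO2 | intermediate
8 | (2R,3R)-2,3-dimethyl-2-[2-(2-methyl-1,3-dioxolan-2-yl)ethyl]cyclohexan-1-one | C[C@@H]1CCCC(=O)[C@]1(C)CCC2(C)OCCO2 | intermediate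
9 | (5R,6R)-5,6-dimethyl-6-[2-(2-methyl-1,3-dioxolan-2-yl)ethyl]cyclohex-1-en-1-yl trifluoromethanesulfonate | C[C@@H]1CCC=C(OS(=O)(=O)C(F)(F)F)[C@]1(C)CCC2(C)OCCO2 | intermediate
10 | (R)-4-benzyl-3-propionyloxazolidin-2-one | CCC(=O)N1[C@H](Cc2ccccc2)COC1=O | starting material
11 | 3-(benzyloxy)propanal | O=CCCOCc1ccccc1 | starting material
12 | (R)-4-benzyl-3-[(2R,3S)-5-(benzyloxy)-3-hydroxy-2-methylpentanoyl]oxazolidin-2-one | C[C@@H](C(=O)N1[C@H](Cc2ccccc2)COC1=O)[C@@H](O)CCOCc3ccccc3 | intermediate
13 | 3-O-TBS ether of 12 | C[C@@H](C(=O)N1[C@H](Cc2ccccc2)COC1=O)[C@@H](O[Si](C)(C)C(C)(C)C)CCOCc3ccccc3 | intermediate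
14 | (R)-4-benzyl-3-[(2R,3S)-3-(TBS-oxy)-5-hydroxy-2-methylpentanoyl]oxazolidin-2-one | C[C@@H](C(=O)N1[C@H](Cc2ccccc2)COC1=O)[C@@H](O[Si](C)(C)C(C)(C)C)CCO | intermediate
15 | (3S,4R)-3-(TBS-oxy)-4-methyl-5-oxo-5-Xc-pentanal | C[C@@H](C(=O)N1[C@H](Cc2ccccc2)COC1=O)[C@@H](O[Si](C)(C)C(C)(C)C)CC=O | intermediate
16 | C1 allylic alcohol, C1 epimers (ring B at C10 joined to the C1–C4/C19 imide chain) | C[C@@H]1CCC=C(C(O)C[C@H](O[Si](C)(C)C(C)(C)C)[C@@H](C)C(=O)N2[C@H](Cc3ccccc3)COC2=O)[C@]1(C)CCC4(C)OCCO4 | intermediate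
17 | C1 enone | C[C@@H]1CCC=C(C(=O)C[C@H](O[Si](C)(C)C(C)(C)C)[C@@H](C)C(=O)N2[C@H](Cc3ccccc3)COC2=O)[C@]1(C)CCC4(C)OCCO4 | intermediate
18 | 1R hydroxy imide (not isolated) | C[C@@H]1CCC=C([C@H](O)C[C@H](O[Si](C)(C)C(C)(C)C)[C@@H](C)C(=O)N2[C@H](Cc3ccccc3)COC2=O)[C@]1(C)CCC4(C)OCCO4 | intermediate
19 | (3R,4S,6R) δ-lactone with cyclohexenyl ring B | O=C1O[C@H](C[C@H](O[Si](C)(C)C(C)(C)C)[C@H]1C)C2=CCC[C@@H](C)[C@@]2(C)CCC3(C)OCCO3 | intermediate
20 | (3R,4S,6R) δ-lactone with C6 enone in ring B (precursor of the key step) | O=C1O[C@H](C[C@H](O[Si](C)(C)C(C)(C)C)[C@H]1C)C2=CC(=O)C[C@@H](C)[C@@]2(C)CCC3(C)OCCO3 | intermediate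
21 | TMS ketene acetal of the lactone with C6 TMS dienol ether (not isolated) | C[Si](C)(C)OC1=C(C)[C@@H](O[Si](C)(C)C(C)(C)C)C[C@@H](O1)C2=CC(O[Si](C)(C)C)=C[C@@H](C)[C@@]2(C)CCC3(C)OCCO3 | intermediate
22 | rearranged TMS ester with C6 TMS enol ether (not isolated) | C[Si](C)(C)OC(=O)[C@@]1(C)[C@@H](O[Si](C)(C)C(C)(C)C)CC=C2[C@H]1C(O[Si](C)(C)C)=C[C@@H](C)[C@@]2(C)CCC3(C)OCCO3 | intermediate
23 | bicyclic C19 acid, C1=C10 alkene, C6 ketone (product of the key step) | OC(=O)[C@@]1(C)[C@@H](O[Si](C)(C)C(C)(C)C)CC=C2[C@H]1C(=O)C[C@@H](C)[C@@]2(C)CCC3(C)OCCO3 | intermediate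
24 | methyl ester of 23 | COC(=O)[C@@]1(C)[C@@H](O[Si](C)(C)C(C)(C)C)CC=C2[C@H]1C(=O)C[C@@H](C)[C@@]2(C)CCC3(C)OCCO3 | intermediate
25 | C5=C10 enone ester with side-chain methyl ketone | COC(=O)[C@@]1(C)[C@@H](O[Si](C)(C)C(C)(C)C)CCC2=C1C(=O)C[C@@H](C)[C@@]2(C)CCC(C)=O | intermediate
26 | ethyl (E)-enoate | COC(=O)[C@@]1(C)[C@@H](O[Si](C)(C)C(C)(C)C)CCC2=C1C(=O)C[C@@H](C)[C@@]2(C)CC/C(C)=C/C(=O)OCC | intermediate
27 | C6,C15,C19-triol (C6 epimers) | OC[C@@]1(C)[C@@H](O[Si](C)(C)C(C)(C)C)CCC2=C1C(O)C[C@@H](C)[C@@]2(C)CC/C(C)=C/CO | intermediate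
28 | C15 TBDPS ether, C6,C19-diol (C6 epimers) | OC[C@@]1(C)[C@@H](O[Si](C)(C)C(C)(C)C)CCC2=C1C(O)C[C@@H](C)[C@@]2(C)CC/C(C)=C/CO[Si](c3ccccc3)(c4ccccc4)C(C)(C)C | intermediate
29 | C6 enone, C19 alcohol | OC[C@@]1(C)[C@@H](O[Si](C)(C)C(C)(C)C)CCC2=C1C(=O)C[C@@H](C)[C@@]2(C)CC/C(C)=C/CO[Si](c3ccccc3)(c4ccccc4)C(C)(C)C | intermediate
30 | C6 enone, C19 acetate | CC(=O)OC[C@@]1(C)[C@@H](O[Si](C)(C)C(C)(C)C)CCC2=C1C(=O)C[C@@H](C)[C@@]2(C)CC/C(C)=C/CO[Si](c3ccccc3)(c4ccccc4)C(C)(C)C | intermediate
31 | C7 hydroxy enone | CC(=O)OC[C@@]1(C)[C@@H](O[Si](C)(C)C(C)(C)C)CCC2=C1C(=O)[C@H](O)[C@@H](C)[C@@]2(C)CC/C(C)=C/CO[Si](c3ccccc3)(c4ccccc4)C(C)(C)C | intermediate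
32 | C3,C7-diol | CC(=O)OC[C@@]1(C)[C@@H](O)CCC2=C1C(=O)[C@H](O)[C@@H](C)[C@@]2(C)CC/C(C)=C/CO[Si](c3ccccc3)(c4ccccc4)C(C)(C)C | intermediate
33 | C3,C6,C7-trione (not isolated) | CC(=O)OC[C@@]1(C)C(=O)CCC2=C1C(=O)C(=O)[C@@H](C)[C@@]2(C)CC/C(C)=C/CO[Si](c3ccccc3)(c4ccccc4)C(C)(C)C | intermediate
34 | C15 TBDPS ether of the target | CC(=O)OC[C@@]1(C)C(=O)CCC2=C1C(=O)C(O)=C(C)[C@@]2(C)CC/C(C)=C/CO[Si](c3ccccc3)(c4ccccc4)C(C)(C)C | intermediate
35 | CNP0512382.1 | CC(=O)OC[C@@]1(C)C(=O)CCC2=C1C(=O)C(O)=C(C)[C@@]2(C)CC/C(C)=C/CO | target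

**Step count**

Total step count: 27. Longest linear sequence: 23 steps (steps 1–7 and 12–27).

**Steps most likely to fail**

**Step 16.**
- What may go wrong: enolisation of the enone towards C1 instead of C7, with loss of the C1 configuration. The C3 silyloxy group may be expelled from the lactone enolate. The silyloxydiene may decay thermally before the strained boat transition state is reached.
- Fallback, from 20 back to 23: the ketone is taken out of play at the alcohol level. Luche reduction (NaBH4, CeCl3·7H2O, MeOH, −78 °C) should give the C6 allylic alcohol F1 with the hydroxyl cis to the C8 methyl, that is, on the ring B face remote from the coming C4–C5 bond. Excess LiN(iPr)2/Me3SiCl then silylates this hydroxyl and forms the bis-silylated ketene acetal F2, in which the lactone is the only enolisable carbonyl group. Heating gives the rearranged silyl ester F3, and mild acid gives the hydroxy acid F4. Dess–Martin oxidation of F4 returns to the route at 23.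

**Step 12.**
- What may go wrong: slow metalation of an enol triflate flanked by quaternary C9, so that reduction of the triflate or loss of silanol from the aldehyde takes over.
- Fallback, from 9 and 15 back to 17: the C1–C10 bond is made at the ketone level by palladium catalysis. Triflate 9 is converted with Me3SnSnMe3, Pd(PPh3)4 and LiCl (THF, 60 °C) into the alkenylstannane F5. Aldehyde 15 is oxidised (Pinnick: NaClO2, NaH2PO4, 2-methylbut-2-ene) to the carboxylic acid F6, which 1-chloro-N,N,2-trimethylpropenylamine turns into the acid chloride F7. Stille acylation of F5 with F7 (Pd2(dba)3, tri(2-furyl)phosphine, THF) gives enone 17 directly and also saves step 13.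

**Step 24.**
- What may go wrong: deprotonation of or acyl transfer at the acetate, or γ-deprotonation at C1 with oxidation at the wrong carbon.
- Fallback, from 30 back to 34: the C7 carbonyl is brought in without a metal enolate. Condensation of 30 with tert-butoxybis(dimethylamino)methane (toluene, 90 °C) should give the enaminone F8. Dye-sensitised photo-oxygenation at −78 °C, where the enaminone is far more reactive than the trisubstituted alkene, cleaves its C=C bond to the dione, which settles as the C3-silylated diosphenol F9. Aqueous HF in MeCN gives the C3 alcohol F10, and Dess–Martin oxidation of its only carbinol returns to the route at 34.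

**Further compounds**

F1 | step 16 | C6 allylic alcohol of lactone 20 (OH cis to the C8 methyl) | O=C1O[C@H](C[C@H](O[Si](C)(C)C(C)(C)C)[C@H]1C)C2=C[C@@H](O)C[C@@H](C)[C@@]2(C)CCC3(C)OCCO3
F2 | step 16 | TMS ketene acetal of F1 with C6 OTMS | C[Si](C)(C)OC1=C(C)[C@@H](O[Si](C)(C)C(C)(C)C)C[C@@H](O1)C2=C[C@@H](O[Si](C)(C)C)C[C@@H](C)[C@@]2(C)CCC3(C)OCCO3
F3 | step 16 | rearranged TMS ester with C6 OTMS | C[Si](C)(C)OC(=O)[C@@]1(C)[C@@H](O[Si](C)(C)C(C)(C)C)CC=C2[C@H]1[C@@H](O[Si](C)(C)C)C[C@@H](C)[C@@]2(C)CCC3(C)OCCO3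
F4 | step 16 | C6 hydroxy C19 acid | OC(=O)[C@@]1(C)[C@@H](O[Si](C)(C)C(C)(C)C)CC=C2[C@H]1[C@@H](O)C[C@@H](C)[C@@]2(C)CCC3(C)OCCO3
F5 | step 12 | ring B alkenyl(trimethyl)stannane | C[C@@H]1CCC=C([Sn](C)(C)C)[C@]1(C)CCC2(C)OCCO2
F6 | step 12 | C1 carboxylic acid of the C1–C4/C19 fragment | C[C@@H](C(=O)N1[C@H](Cc2ccccc2)COC1=O)[C@@H](O[Si](C)(C)C(C)(C)C)CC(=O)O
F7 | step 12 | C1 acid chloride of the C1–C4/C19 fragment | C[C@@H](C(=O)N1[C@H](Cc2ccccc2)COC1=O)[C@@H](O[Si](C)(C)C(C)(C)C)CC(=O)Cl
F8 | step 24 | C7 (E)-dimethylaminomethylidene enone | CC(=O)OC[C@@]1(C)[C@@H](O[Si](C)(C)C(C)(C)C)CCC2=C1C(=O)/C(=C/N(C)C)[C@@H](C)[C@@]2(C)CC/C(C)=C/CO[Si](c3ccccc3)(c4ccccc4)C(C)(C)C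
F9 | step 24 | diosphenol with C3 OTBS | CC(=O)OC[C@@]1(C)[C@@H](O[Si](C)(C)C(C)(C)C)CCC2=C1C(=O)C(O)=C(C)[C@@]2(C)CC/C(C)=C/CO[Si](c3ccccc3)(c4ccccc4)C(C)(C)C
F10 | step 24 | diosphenol with free C3 OH | CC(=O)OC[C@@]1(C)[C@@H](O)CCC2=C1C(=O)C(O)=C(C)[C@@]2(C)CC/C(C)=C/CO[Si](c3ccccc3)(c4ccccc4)C(C)(C)C
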